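**Retrosynthetic overview**
- Feature: ring B (C5–C10) is a cyclohexene. Its C7=C8 bond carries the C12 ester on C8, and the neighbouring C9 carries the C11 carbonyl carbon. This pattern corresponds to an alkylidene phosphonoacetate (C9=C8) joined to a C7 aldehyde.
- Key cut: C9–C10 (Michael addition) and C7=C8 (Horner–Wadsworth–Emmons) are broken together. This leads back to ring A silyl dienol ether aldehyde 21 and acceptor 24.
- Ring A is made first. A catalytic malonate Michael addition sets C5 and a Dieckmann closure follows. The spare malonate ester stays on C4 until the enol ether is fixed, so no symmetric 1,3-dione can erase C5. C4 is then built by two alkylations anti to the C5 arm, and the vinylogous ester is transposed to the chloroenone.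
- Ring B is made second (step 13). The endgame is side-chain epoxide (mask and stereocentre), C1 reduction, C2=C3 hydrogenation to the 3β-chloride, acid-free silyl triflate unmasking, and conversion of the C11 acid to the aldehyde.

Key step: step 13

Numbering used below: ring A = C1, C2, C3, C4, C5, C10; ring B = C5 to C10; C11 on C9; C12 on C8; α = face of 5-H; β = face of the C10 methyl.

Assumption: the (S,S) primary amine–thiourea of step 2 is taken to deliver malonate to the face of 3 that gives (R)-5. Its enantiomer is equally available and would be used if the sense proved opposite.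

**Step 1**
Reactants: 1 3-butenal diethyl acetal (4,4-diethoxybut-1-ene); 2 methyl vinyl ketone
Product: 3 (E)-6,6-diethoxyhex-3-en-2-one
Conditions: second-generation Hoveyda–Grubbs catalyst (2 mol %), 2 (3 equiv), CH2Cl2, 40 °C
Reagents that add atoms: none
Why: Olefin cross-metathesis of a terminal alkene with an electron-poor enone should give the E-enone selectively, and the acetal is inert to the ruthenium carbene.

**Step 2**
Reactants: 3 (E)-6,6-diethoxyhex-3-en-2-one; 4 dimethyl malonate
Product: 5 dimethyl 2-[(3R)-1,1-diethoxy-5-oxohexan-3-yl]propanedioate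
Conditions: 1-[(1S,2S)-2-amino-1,2-diphenylethyl]-3-[3,5-bis(trifluoromethyl)phenyl]thiourea (10 mol %), PhCO2H (10 mol %), toluene, 40 °C
Reagents that add atoms: none
Why: In this organocatalytic asymmetric Michael addition the primary amine forms the iminium ion of 3 and the thiourea holds the malonate, so one face of C5 is attacked and C5 is set by the catalyst, while the nearly neutral medium should keep the δ-ethoxy groups from eliminating.

**Step 3**
Reactants: 5 Michael adduct
Product: 7 methyl (6R)-6-(2,2-diethoxyethyl)-2,4-dioxocyclohexane-1-carboxylate (enol forms; C1 epimers), via sodium enolate 6 (not isolated)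
Conditions: NaOMe (1.2 equiv), MeOH, reflux; then 1 M HCl (1.2 equiv), 0 °C
Reagents that add atoms: none
Why: The Dieckmann-type acylation of the methyl ketone enolate by one malonate ester closes ring A (6-exo-trig) and is driven by the stabilised enolate 6, while the ester left on C4 keeps the dione unsymmetrical so that C5 remains a stereocentre.

**Step 4**
Reactants: 7 dione ester
Product: 8 methyl (6S)-6-(2,2-diethoxyethyl)-4-ethoxy-2-oxocyclohex-3-ene-1-carboxylate
Conditions: HC(OEt)3, EtOH, TsOH·H2O (5 mol %), 25 °C
Reagents that add atoms: triethyl orthoformate, CCOC(OCC)OCC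
Why: Acid-catalysed enol ether formation should take place at the less hindered C1 carbonyl, remote from the ester-bearing C4, and the minor C3 regioisomer is removed here because after loss of the ester it would be the enantiomer of 9.

**Step 5**
Reactants: 8 enol ether ester
Product: 9 (5S)-5-(2,2-diethoxyethyl)-3-ethoxycyclohex-2-en-1-one
Conditions: LiCl, H2O, DMSO, 130 °C
Reagents that add atoms: none
Why: Krapcho dealkoxycarbonylation removes the methyl β-keto ester under neutral conditions, and because the enol ether already distinguishes C1 from C3 no achiral dione intervenes and C5 is kept.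

**Step 6**
Reactants: 9 vinylogous ester
Product: 11 (5S)-5-(2,2-diethoxyethyl)-3-ethoxy-6-methylcyclohex-2-en-1-one (C6 epimers; trans major), via lithium enolate 10 (not isolated)
Conditions: LiN(iPr)2, THF, −78 °C; MeI, −78 to −20 °C
Reagents that add atoms: iodomethane, CI
Why: This is a kinetic α′-deprotonation and methylation of a vinylogous ester (Stork–Danheiser alkylation) at C4, and the new centre is planarised again in step 7.

**Step 7**
Reactants: 11 6-methyl vinylogous ester; 12 5-iodo-2-methylpent-2-ene
Product: 14 (5S,6S)-5-(2,2-diethoxyethyl)-3-ethoxy-6-methyl-6-(4-methylpent-3-en-1-yl)cyclohex-2-en-1-one, via lithium enolate 13 (not isolated)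
Conditions: LiN(iPr)2, THF, −78 to 0 °C; DMPU; 12, 0 °C to rt
Reagents that add atoms: none
Why: In this second α′-enolate alkylation the C5 arm of 13 stands pseudo-axial to avoid A(1,2) strain with the C4 methyl, so the iodide is attacked on the opposite face, which sets quaternary C4 with the side chain trans to the arm and the methyl β.

**Step 8**
Reactants: 14 quaternary vinylogous ester
Product: 15 (4S,5R)-3-chloro-5-(2,2-diethoxyethyl)-4-methyl-4-(4-methylpent-3-en-1-yl)cyclohex-2-en-1-one
Conditions: (COCl)2 (1.3 equiv), 2,6-di-tert-butylpyridine (0.2 equiv), CH2Cl2, 0 °C to rt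
Reagents that add atoms: oxalyl chloride, O=C(Cl)C(=O)Cl
Why: O-acylation of the C3 carbonyl, chloride addition–elimination at C3 and dealkylation of the ethyl oxocarbenium ion by chloride (Vilsmeier-type chlorodeoxygenation with 1,3-carbonyl transposition) place chlorine on the hindered C3, which chlorination of the free dione would not do, and the hindered pyridine traps HCl so that the acetal and the alkene survive.

**Step 9**
Reactants: 15 chloroenone
Product: 17 (4S,5R)-3-chloro-5-(2,2-diethoxyethyl)-4,6-dimethyl-4-(4-methylpent-3-en-1-yl)cyclohex-2-en-1-one (C6 epimers), via lithium enolate 16 (not isolated)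
Conditions: LiN(iPr)2 (1.05 equiv), THF, −78 °C; MeI
Reagents that add atoms: iodomethane, CI
Why: Because C4 is quaternary only C10 can be deprotonated, so kinetic enolate methylation should be regiospecific, and the new C10 centre is planarised in step 10.

**Step 10**
Reactants: 17 C10-methyl chloroenone
Product: 19 triethylsilyl dienol ether of 17 (C1–OSiEt3; C1=C10; C2=C3–Cl; 4S; 5R; acetal intact), via potassium dienolate 18 (not isolated)
Conditions: KN(SiMe3)2, THF, −78 °C; Et3SiCl
Reagents that add atoms: chlorotriethylsilane, CC[Si](Cl)(CC)CC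
Why: O-silylation of the only possible enolate gives the tetrasubstituted cross-conjugated silyl dienol ether, and it is done while C7 is still an acetal because a free aldehyde would be enolised and silylated first.

**Step 11**
Reactants: 19 silyl dienol ether acetal
Product: 21 2-[(1R,6S)-5-chloro-2,6-dimethyl-6-(4-methylpent-3-en-1-yl)-3-(triethylsilyloxy)cyclohexa-2,4-dien-1-yl]acetaldehyde, via lutidinium salt 20 (not isolated)
Conditions: Et3SiOTf, 2,6-lutidine, CH2Cl2, 0 °C; then H2O
Reagents that add atoms: water, O
Why: A silyl triflate with 2,6-lutidine turns an aldehyde acetal into a pyridinium N,O-acetal salt that water hydrolyses under weakly basic conditions, so the aldehyde is freed without acid and the silyl dienol ether should survive.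

**Step 12**
Reactants: 22 methyl diethylphosphonoacetate; 23 tert-butyl glyoxylate
Product: 24 4-tert-butyl 1-methyl (E)-2-(diethoxyphosphoryl)but-2-enedioate
Conditions: piperidine (10 mol %), AcOH (10 mol %), toluene, 4 Å MS, 60 °C
Reagents that add atoms: none
Why: In this Knoevenagel condensation the amine–acid catalyst dehydrates the aldol adduct with phosphorus retained instead of olefinating, and the tert-butyl ester tolerates the medium.

**Step 13**
Reactants: 21 ring A silyl dienol ether aldehyde; 24 alkylidene phosphonoacetate
Product: 27 trans-decalin chloroenone diester (3-chloro-1-oxo-2,7-diene; 4β-Me; 4α-homoprenyl; 5α-H; 10β-Me; 9β-CO2tBu; 8-CO2Me), via ammonium dienolate 25 (not isolated), via phosphonate carbanion 26 (not isolated)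
Conditions: 24 (1.5 equiv), Bu4N[Ph3SiF2] (1.1 equiv, slow addition), THF (0.02 M), 4 Å MS, −78 to 0 °C; pH 7 buffer
Reagents that add atoms: none
Why: Fluoride from the silicate removes the triethylsilyl group and frees the cross-conjugated dienolate 25, which can bond only through C10 because C4 is quaternary, and it adds to C9 of 24, the alkene carbon whose attack leaves the charge on C8 between phosphoryl and ester (carbanion 26). This carbanion attacks the tethered C7 aldehyde and expels diethyl phosphate, so the sequence is a Mukaiyama–Michael addition followed by an intramolecular Horner–Wadsworth–Emmons olefination, the known phosphonoacrylate Michael–olefination route to cycloalkene carboxylates. Ring B closes by a chair-like 6-exo-trig addition of C8 to the C7 carbonyl, whereas attack of C10 on C7 would need a four-membered ring, so the free aldehyde cannot quench the dienolate within the molecule. C10 should be set by approach of 24 to the α face, anti to the C5 arm that A(1,2) strain with the C10 methyl holds pseudo-axial, which gives the trans fusion with the methyl axial. C9 is set kinetically in the same bond formation and in the closure that carries the tert-butyl ester equatorial (β), and it should not equilibrate afterwards, nor should the 7-ene slip into conjugation with C11, because diethyl phosphate is the only anion left. The step needs C- over O-attack, C9 over C8 regiochemistry and Michael addition ahead of intermolecular aldol reaction or proton transfer from C6, and these are served by the triply activated acceptor in excess, high dilution and slow release of fluoride.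

**Step 14**
Reactants: 27 chloroenone diester
Product: 28 side-chain (R)-epoxide of 27 (2,2-dimethyl-3-alkyloxirane)
Conditions: D-fructose-derived ketone (1,2:4,5-di-O-isopropylidene-β-D-erythro-2,3-hexodiulo-2,6-pyranose, 30 mol %), KHSO5 (as 2KHSO5·KHSO4·K2SO4), K2CO3, Bu4NHSO4, MeCN–CH2(OMe)2–aq. Na2B4O7 buffer, 0 °C
Reagents that add atoms: potassium peroxymonosulfate, [K+].[O-]S(=O)(=O)OO
Why: In the Shi asymmetric epoxidation the electrophilic dioxirane reacts only with the electron-rich trisubstituted alkene, the D-fructose ketone sets the R epoxide carbon by reagent control, and the epoxide also masks this alkene from borane and hydrogen in steps 15 and 16.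

**Step 15**
Reactants: 28 epoxy chloroenone
Product: 29 1α-allylic alcohol (1S; C2=C3–Cl retained)
Conditions: (R)-Me-CBS oxazaborolidine (0.5 equiv), BH3·SMe2, toluene, −20 °C; MeOH
Reagents that add atoms: none
Why: In the Corey–Bakshi–Shibata reduction the ketone binds with the fully substituted C10 as the large group, so the (R)-catalyst should deliver hydride to the β face and give the axial 1α-alcohol against the substrate preference for α attack, while esters, epoxide and vinyl chloride are left alone at this temperature.

**Step 16**
Reactants: 29 1α-allylic alcohol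
Product: 30 3β-chloro-1α-ol (saturated ring A; 7-ene retained)
Conditions: [Ir(cod)(PCy3)(py)]PF6 (10 mol %), H2 (1 to 10 bar), CH2Cl2, 25 °C
Reagents that add atoms: none
Why: In this hydroxyl-directed homogeneous hydrogenation the 1α-hydroxyl binds iridium and hydrogen is delivered to the α face of C2=C3, which is also the face free of the two axial methyls, so C3 receives α-H and keeps chlorine β (equatorial), and the electron-poor undirected 7-ene should be slower.

**Step 17**
Reactants: 30 3β-chloro-1α-ol
Product: 32 C11 carboxylic acid with 1α-OSiEt3 and (R)-CH(OSiEt3)C(CH3)=CH2 side chain, via silyl ester 31 (not isolated)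
Conditions: Et3SiOTf (6 equiv), 2,6-lutidine (8 equiv), CH2Cl2, −78 °C to rt; pH 7 buffer
Reagents that add atoms: triethylsilyl triflate, CC[Si](CC)(CC)OS(=O)(=O)C(F)(F)F
Why: One acid-free reagent pair carries out three known silyl triflate reactions (hydroxyl silylation, epoxide-to-allylic silyl ether isomerisation by C–O cleavage at the tertiary carbon with retention at the carbinol carbon, and tert-butyl ester cleavage with loss of isobutene), which avoids a protic acid that the epoxide could not survive.

**Step 18**
Reactants: 32 C11 acid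
Product: 34 C11 aldehyde bis(triethylsilyl) ether, via acid chloride 33 (not isolated)
Conditions: Me2C=C(Cl)NMe2, CH2Cl2, 0 °C; then LiAlH(OtBu)3, THF, −78 °C
Reagents that add atoms: none
Why: The neutral α-chloroenamine converts the hindered acid to its chloride without base, and partial reduction of an acid chloride by the bulky alkoxyaluminium hydride should stop at the aldehyde, leaving the methyl enoate, the chloride and the C9 configuration untouched.

**Step 19**
Reactants: 34 aldehyde bis(silyl ether)
Product: 35 target CNP0159496.2
Conditions: HF·pyridine, pyridine, THF, 0 °C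
Reagents that add atoms: none
Why: Buffered fluoride desilylation is mildly acidic, so both triethylsilyl ethers should be cleaved without epimerising the base-sensitive 9β-aldehyde.

**Compound list**
1 | 3-butenal diethyl acetal | C=CCC(OCC)OCC | starting material
2 | methyl vinyl ketone | CC(=O)C=C | starting material
3 | (E)-6,6-diethoxyhex-3-en-2-one | CC(=O)/C=C/CC(OCC)OCC | intermediate
4 | dimethyl malonate | COC(=O)CC(=O)OC | starting material
5 | dimethyl 2-[(3R)-1,1-diethoxy-5-oxohexan-3-yl]propanedioate | COC(=O)C(C(=O)OC)[C@@H](CC(C)=O)CC(OCC)OCC | intermediate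
6 | sodium enolate of 7 | [Na+].COC(=O)C1C(=O)C=C([O-])C[C@H]1CC(OCC)OCC | intermediate
7 | methyl (6R)-6-(2,2-diethoxyethyl)-2,4-dioxocyclohexane-1-carboxylate | COC(=O)C1C(=O)CC(=O)C[C@H]1CC(OCC)OCC | intermediate
8 | methyl (6S)-6-(2,2-diethoxyethyl)-4-ethoxy-2-oxocyclohex-3-ene-1-carboxylate | COC(=O)C1C(=O)C=C(OCC)C[C@H]1CC(OCC)OCC | intermediate
9 | (5S)-5-(2,2-diethoxyethyl)-3-ethoxycyclohex-2-en-1-one | O=C1C=C(OCC)C[C@@H](CC(OCC)OCC)C1 | intermediate
10 | lithium α′-enolate of 9 | [Li+].CCOC1=CC([O-])=C[C@H](CC(OCC)OCC)C1 | intermediate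
11 | (5S)-5-(2,2-diethoxyethyl)-3-ethoxy-6-methylcyclohex-2-en-1-one (C6 epimers) | O=C1C=C(OCC)C[C@@H](CC(OCC)OCC)C1C | intermediate
12 | 5-iodo-2-methylpent-2-ene | CC(C)=CCCI | starting material
13 | lithium α′-enolate of 11 | [Li+].CCOC1=CC([O-])=C(C)[C@H](CC(OCC)OCC)C1 | intermediate
14 | (5S,6S)-5-(2,2-diethoxyethyl)-3-ethoxy-6-methyl-6-(4-methylpent-3-en-1-yl)cyclohex-2-en-1-one | O=C1C=C(OCC)C[C@@H](CC(OCC)OCC)[C@]1(C)CCC=C(C)C | intermediate
15 | (4S,5R)-3-chloro-5-(2,2-diethoxyethyl)-4-methyl-4-(4-methylpent-3-en-1-yl)cyclohex-2-en-1-one | O=C1C=C(Cl)[C@@](C)(CCC=C(C)C)[C@H](CC(OCC)OCC)C1 | intermediate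
16 | lithium α′-enolate of 15 | [Li+].[O-]C1=C[C@@H](CC(OCC)OCC)[C@](C)(CCC=C(C)C)C(Cl)=C1 | intermediate
17 | (4S,5R)-3-chloro-5-(2,2-diethoxyethyl)-4,6-dimethyl-4-(4-methylpent-3-en-1-yl)cyclohex-2-en-1-one (C6 epimers) | O=C1C=C(Cl)[C@@](C)(CCC=C(C)C)[C@H](CC(OCC)OCC)C1C | intermediate
18 | potassium dienolate of 17 | [K+].[O-]C1=C(C)[C@@H](CC(OCC)OCC)[C@](C)(CCC=C(C)C)C(Cl)=C1 | intermediate
19 | triethylsilyl dienol ether of 17, acetal intact | CC(C)=CCC[C@]1(C)C(Cl)=CC(O[Si](CC)(CC)CC)=C(C)[C@H]1CC(OCC)OCC | intermediate
20 | 2,6-lutidinium N,O-acetal triflate | CC(C)=CCC[C@]1(C)C(Cl)=CC(O[Si](CC)(CC)CC)=C(C)[C@H]1CC(OCC)[n+]1c(C)cccc1C.[O-]S(=O)(=O)C(F)(F)F | intermediate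
21 | ring A chloro silyl dienol ether with acetaldehyde arm on C5 | CC(C)=CCC[C@]1(C)C(Cl)=CC(O[Si](CC)(CC)CC)=C(C)[C@H]1CC=O | intermediate
22 | methyl diethylphosphonoacetate | CCOP(=O)(CC(=O)OC)OCC | starting material
23 | tert-butyl glyoxylate | O=CC(=O)OC(C)(C)C | starting material
24 | 4-tert-butyl 1-methyl (E)-2-(diethoxyphosphoryl)but-2-enedioate | CCOP(=O)(OCC)/C(C(=O)OC)=C/C(=O)OC(C)(C)C | intermediate
25 | tetrabutylammonium dienolate from 21 | CCCC[N+](CCCC)(CCCC)CCCC.CC(C)=CCC[C@]1(C)C(Cl)=CC([O-])=C(C)[C@H]1CC=O | intermediate
26 | tetrabutylammonium phosphonate carbanion (Michael adduct) | CCCC[N+](CCCC)(CCCC)CCCC.CC(C)=CCC[C@]1(C)C(Cl)=CC(=O)[C@](C)([C@@H](C(=O)OC(C)(C)C)[C-](C(=O)OC)P(=O)(OCC)OCC)[C@H]1CC=O | intermediate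
27 | trans-fused chloroenone with ring B diester | CC(C)=CCC[C@]1(C)C(Cl)=CC(=O)[C@]2(C)[C@@H](C(=O)OC(C)(C)C)C(C(=O)OC)=CC[C@@H]12 | intermediate
28 | side-chain (R)-epoxide of 27 | CC1(C)O[C@@H]1CC[C@]2(C)C(Cl)=CC(=O)[C@]3(C)[C@@H](C(=O)OC(C)(C)C)C(C(=O)OC)=CC[C@@H]23 | intermediate
29 | 1α-allylic alcohol | CC1(C)O[C@@H]1CC[C@]2(C)C(Cl)=C[C@H](O)[C@]3(C)[C@@H](C(=O)OC(C)(C)C)C(C(=O)OC)=CC[C@@H]23 | intermediate
30 | 3β-chloro-1α-ol | CC1(C)O[C@@H]1CC[C@]2(C)[C@@H](Cl)C[C@H](O)[C@]3(C)[C@@H](C(=O)OC(C)(C)C)C(C(=O)OC)=CC[C@@H]23 | intermediate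
31 | C11 triethylsilyl ester bis(triethylsilyl) ether | C=C(C)[C@H](O[Si](CC)(CC)CC)CC[C@]1(C)[C@@H](Cl)C[C@H](O[Si](CC)(CC)CC)[C@]2(C)[C@@H](C(=O)O[Si](CC)(CC)CC)C(C(=O)OC)=CC[C@@H]12 | intermediate
32 | C11 acid bis(triethylsilyl) ether | C=C(C)[C@H](O[Si](CC)(CC)CC)CC[C@]1(C)[C@@H](Cl)C[C@H](O[Si](CC)(CC)CC)[C@]2(C)[C@@H](C(=O)O)C(C(=O)OC)=CC[C@@H]12 | intermediate
33 | C11 acid chloride | C=C(C)[C@H](O[Si](CC)(CC)CC)CC[C@]1(C)[C@@H](Cl)C[C@H](O[Si](CC)(CC)CC)[C@]2(C)[C@@H](C(Cl)=O)C(C(=O)OC)=CC[C@@H]12 | intermediate
34 | C11 aldehyde bis(triethylsilyl) ether | C=C(C)[C@H](O[Si](CC)(CC)CC)CC[C@]1(C)[C@@H](Cl)C[C@H](O[Si](CC)(CC)CC)[C@]2(C)[C@@H](C=O)C(C(=O)OC)=CC[C@@H]12 | intermediate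
35 | CNP0159496.2 | C=C(C)[C@H](O)CC[C@]1(C)[C@@H](Cl)C[C@H](O)[C@]2(C)[C@@H](C=O)C(C(=O)OC)=CC[C@@H]12 | target

Total step count: 19. Longest linear sequence: 18 (steps 1 to 11 and 13 to 19; step 12 is the side branch).

**Steps most likely to fail**

Step 13.
- What may go wrong: bond formation at the fully substituted C10 is slow. Proton transfer from C6 of the aldehyde to the dienolate and intermolecular aldol addition may outrun it.
- Facial selectivity at C10 may erode because the C4 side chain also leans over the α face, and selectivity at C9 rests on kinetics alone.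
- Fallback: the two bond formations are separated and the aldehyde stays masked while the quaternary centre is made. The fallback sets out from 19.
- Treatment of 19 with 24 and Bu4N[Ph3SiF2] in THF, followed by an NH4Cl quench, should give the open-chain phosphonate adduct with the acetal intact F1. No aldehyde competes at this stage, and the C9 and C10 isomers can be separated.
- Hydrolysis with pyridinium tosylate in aqueous acetone gives the keto aldehyde phosphonate F2. A separate Masamune–Roush olefination (LiCl, DBU, MeCN, 0 °C) closes ring B and returns to the route at 27.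

Step 15.
- What may go wrong: hydride delivery to the α face, anti to the axial C10 methyl, is the substrate's own preference. It may override the catalyst or run through uncatalysed borane, giving poor facial selectivity at C1.
- Fallback: the substrate bias is accepted and the centre is inverted. The fallback sets out from 28.
- Luche reduction (NaBH4, CeCl3·7H2O, MeOH, −78 °C) should give the 1β-allylic alcohol F3.
- Mitsunobu reaction (4-nitrobenzoic acid, PPh3, diisopropyl azodicarboxylate, toluene) gives the inverted 1α 4-nitrobenzoate F4.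
- Methanolysis (K2CO3, MeOH, 0 °C) returns to the route at 29.

Step 16.
- What may go wrong: chlorine may be lost by β-chloride elimination from an iridium alkyl or by hydrogenolysis. The acidic iridium hydride may rearrange the epoxide. Turnover may also stall at the alkene next to quaternary C4.
- Fallback: metal insertion is replaced by radical hydrogen-atom transfer. The fallback sets out from 29.
- Conditions are Co(acac)2, tBuOOH, Et3SiH and cyclohexa-1,4-diene in n-propanol at rt, the known hydrogenation of alkenyl halides to alkyl halides.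
- Hydrogen adds to C2 and the α-chloro radical at C3 is quenched from the α face, which is free of the two axial methyls. This gives the equatorial 3β-chloride independently of the hydroxyl group.
- The fallback returns to the route at 30 and makes no compound outside the list (F0).

**Further compounds**
F1 | step 13 | open-chain phosphonate adduct with the acetal intact (C8 epimers) | CC(C)=CCC[C@]1(C)C(Cl)=CC(=O)[C@](C)([C@@H](C(=O)OC(C)(C)C)C(C(=O)OC)P(=O)(OCC)OCC)[C@H]1CC(OCC)OCC
F2 | step 13 | keto aldehyde phosphonate (C8 epimers) | CC(C)=CCC[C@]1(C)C(Cl)=CC(=O)[C@](C)([C@@H](C(=O)OC(C)(C)C)C(C(=O)OC)P(=O)(OCC)OCC)[C@H]1CC=O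
F3 | step 15 | 1β-allylic alcohol | CC1(C)O[C@@H]1CC[C@]2(C)C(Cl)=C[C@@H](O)[C@]3(C)[C@@H](C(=O)OC(C)(C)C)C(C(=O)OC)=CC[C@@H]23
F4 | step 15 | 1α 4-nitrobenzoate | CC1(C)O[C@@H]1CC[C@]2(C)C(Cl)=C[C@H](OC(=O)c4ccc(cc4)[N+](=O)[O-])[C@]3(C)[C@@H](C(=O)OC(C)(C)C)C(C(=O)OC)=CC[C@@H]23
F0 | step 16 | none | none
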